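The oxolane ring is disconnected at O1–C2 (the benzylic ether bond) and at C3–C4. The feature exploited is that C4 carries an aryl ketone and C3 a hydroxymethyl group: written as a 1-arylvinyl and a formyl group, they turn O1–C5–C4 into a vinyl oxirane and C2–C3 into a cinnamaldehyde. One operation, co-catalysed by zerovalent palladium and a chiral secondary amine, joins the two by oxa-Michael addition and enamine allylation, closes the oxolane and sets C2 and C3. C4, which ends up alpha to the ketone, is equilibrated to the all-trans ring at the end. The precursor pair is an aryl enal and a racemic 2-(1-arylvinyl)oxirane, both as triisopropylsilyl ethers.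

Key step: step 5

Remark: atoms are numbered as in the oxolane (O1, C2 aryl, C3 hydroxymethyl, C4 aroyl, C5), which makes the target (2S,3R,4S), all-trans; Ar denotes 4-methoxy-3-(triisopropylsilyloxy)phenyl; 5-iodo-2-methoxyphenol and buta-2,3-dien-1-ol are assumed to be purchasable.

Step 1
Reactants: 1 isovanillin (3-hydroxy-4-methoxybenzaldehyde)
Product: 2 4-methoxy-3-(triisopropylsilyloxy)benzaldehyde
Conditions: TIPSCl, imidazole, DMF, rt
Reagents that add atoms: triisopropylsilyl chloride CC(C)[Si](Cl)(C(C)C)C(C)C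
Why: Silyl ether formation masks the phenol, which would otherwise be O-allylated by the π-allylpalladium species of step 5, and the triisopropylsilyl group is chosen because it tolerates carbonate, borohydride and periodate.

Step 2
Reactants: 2 4-methoxy-3-(triisopropylsilyloxy)benzaldehyde
Product: 3 (E)-3-Ar-prop-2-enal
Conditions: Ph3P=CHCHO (1.05 equiv), toluene, 80 °C
Reagents that add atoms: (triphenylphosphoranylidene)acetaldehyde O=CC=P(c1ccccc1)(c1ccccc1)c1ccccc1
Why: Wittig olefination with the stabilised formylmethylene ylide should give the E-enal, and keeping the ylide near one equivalent limits a second homologation.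

Step 3
Reactants: 4 5-iodo-2-methoxyphenol
Product: 5 (5-iodo-2-methoxyphenoxy)triisopropylsilane
Conditions: TIPSCl, imidazole, DMF, rt
Reagents that add atoms: triisopropylsilyl chloride CC(C)[Si](Cl)(C(C)C)C(C)C
Why: Silyl ether formation protects the phenol against O-allylation and against the carbonate base of step 4, for which a triisopropylsilyl aryl ether is robust enough.

Step 4
Reactants: 5 (5-iodo-2-methoxyphenoxy)triisopropylsilane; 6 buta-2,3-dien-1-ol
Product: 7 rac-2-(1-Ar-ethenyl)oxirane
Conditions: Pd(PPh3)4 (5 mol %), K2CO3, DMF, 60 °C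
Reagents that add atoms: none
Why: This is the known coupling–cyclisation of 2,3-allenols with aryl iodides, in which oxidative addition, carbopalladation of the allene at its central carbon to a 2-aryl-π-allylpalladium intermediate and 3-exo attack of the alkoxide on the substituted allyl terminus should give the vinyl oxirane, whose stereocentre may be racemic because step 5 erases it.

Step 5
Reactants: 3 (E)-3-Ar-prop-2-enal; 7 rac-2-(1-Ar-ethenyl)oxirane (1.5 equiv)
Product: 9 [(2S,3R,4R)-2-Ar-4-(1-Ar-ethenyl)oxolan-3-yl]methanol, via oxolane-3-carbaldehyde 8 (not isolated)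
Conditions: Pd(PPh3)4 (5 mol %), (S)-2-[diphenyl(trimethylsilyloxy)methyl]pyrrolidine (20 mol %), PhCO2H (20 mol %), THF, rt; then NaBH4, MeOH, 0 °C
Reagents that add atoms: none
Why: Proposed new method: zerovalent palladium should ionise racemic 7 to a zwitterionic 2-aryl-π-allylpalladium alkoxide (its enantiomeric forms interconvert by π–σ–π through the CH2 terminus), the alkoxide adds to C-β of the iminium ion formed from 3 and the amine (O1–C2), the resulting enamine attacks the substituted allyl terminus (C3–C4), hydrolysis releases aldehyde 8 and both catalysts, and NaBH4 reduces the formyl group before C3 can drift. The closest known reactions are the amine/palladium co-catalysed formal [3+2] cycloadditions of vinylcyclopropanes and N-sulfonyl vinylaziridines with enals and the palladium-catalysed oxa-Michael/allylic alkylation [3+2] of vinyl oxiranes with doubly activated alkenes; the new element is pairing a vinyl oxirane with an iminium-activated enal. The oxolane closes in the second bond-forming event by 5-exo attack of the enamine carbon on the proximal allyl terminus, the arylvinyl unit staying exocyclic, whereas attack at the distal CH2 would need a seven-membered ring. C2 is set by the catalyst, whose silyloxydiphenylmethyl group shields one face of the E,s-trans iminium ion so that oxygen should add to the Si face of C-β (2S); C3 follows by relay, the enamine reacting anti to the new C2 aryl group (2,3-trans, also the outcome of enamine equilibration); C4 is expected trans to C3 on steric grounds but is not relied on, because step 7 equilibrates it. The step needs 1,4- over 1,2-addition of the alkoxide (iminium activation; 1,2-adducts are reversible N,O-acetals), capture of the zwitterion faster than its collapse to 7 or to a 3-aryl-2,5-dihydrofuran (7 is used in excess), and no N-allylation of the hindered amine.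

Step 6
Reactants: 9 [(2S,3R,4R)-2-Ar-4-(1-Ar-ethenyl)oxolan-3-yl]methanol
Product: 11 [(3S,4R,5S)-5-Ar-4-(hydroxymethyl)oxolan-3-yl](Ar)methanone, via diol 10 (not isolated)
Conditions: OsO4 (2 mol %), NaIO4, 2,6-lutidine, dioxane–H2O (3:1), rt
Reagents that add atoms: osmium tetroxide O=[Os](=O)(=O)=O (catalytic oxygen carrier); sodium periodate [Na+].[O-]I(=O)(=O)=O (terminal oxidant)
Why: Lemieux–Johnson oxidation (dihydroxylation of the 1,1-disubstituted alkene, then periodate cleavage of diol 10) should unveil the aryl ketone without touching the electron-rich arenes, the silyl ethers or the primary alcohol, and any drift at C4 is harmless.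

Step 7
Reactants: 11 [(3S,4R,5S)-5-Ar-4-(hydroxymethyl)oxolan-3-yl](Ar)methanone
Product: 12 (3-hydroxy-4-methoxyphenyl)[(3S,4R,5S)-5-(3-hydroxy-4-methoxyphenyl)-4-(hydroxymethyl)oxolan-3-yl]methanone (target)
Conditions: TBAF, THF, 0 °C to rt; then K2CO3, MeOH, rt (argon); aq NH4Cl
Reagents that add atoms: none
Why: Fluoride cleaves both aryl silyl ethers and the basic medium should equilibrate C4 through the ketone enolate to the all-trans oxolane (thermodynamic control anchored by the non-epimerisable C3, with any 3,4-cis material or its cis-fused hemiketal draining into the trans hydroxy ketone), while ring opening by β-elimination is stereoelectronically disfavoured as the reverse of a 5-endo-trig closure.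

Compound list
1 | isovanillin (3-hydroxy-4-methoxybenzaldehyde) | COc1ccc(C=O)cc1O | starting material
2 | 4-methoxy-3-(triisopropylsilyloxy)benzaldehyde | COc1ccc(C=O)cc1O[Si](C(C)C)(C(C)C)C(C)C | intermediate
3 | (E)-3-[4-methoxy-3-(triisopropylsilyloxy)phenyl]prop-2-enal | COc1ccc(/C=C/C=O)cc1O[Si](C(C)C)(C(C)C)C(C)C | intermediate
4 | 5-iodo-2-methoxyphenol | COc1ccc(I)cc1O | starting material
5 | (5-iodo-2-methoxyphenoxy)triisopropylsilane | COc1ccc(I)cc1O[Si](C(C)C)(C(C)C)C(C)C | intermediate
6 | buta-2,3-dien-1-ol | C=C=CCO | starting material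
7 | rac-2-{1-[4-methoxy-3-(triisopropylsilyloxy)phenyl]ethenyl}oxirane | COc1ccc(C(=C)C2CO2)cc1O[Si](C(C)C)(C(C)C)C(C)C | intermediate
8 | (2S,3S,4R)-2-[4-methoxy-3-(triisopropylsilyloxy)phenyl]-4-{1-[4-methoxy-3-(triisopropylsilyloxy)phenyl]ethenyl}oxolane-3-carbaldehyde | COc1ccc(C(=C)[C@@H]2CO[C@H](c3ccc(OC)c(O[Si](C(C)C)(C(C)C)C(C)C)c3)[C@H]2C=O)cc1O[Si](C(C)C)(C(C)C)C(C)C | intermediate
9 | [(2S,3R,4R)-2-[4-methoxy-3-(triisopropylsilyloxy)phenyl]-4-{1-[4-methoxy-3-(triisopropylsilyloxy)phenyl]ethenyl}oxolan-3-yl]methanol | COc1ccc(C(=C)[C@@H]2CO[C@H](c3ccc(OC)c(O[Si](C(C)C)(C(C)C)C(C)C)c3)[C@H]2CO)cc1O[Si](C(C)C)(C(C)C)C(C)C | intermediate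
10 | 1-[(3S,4R,5S)-4-(hydroxymethyl)-5-[4-methoxy-3-(triisopropylsilyloxy)phenyl]oxolan-3-yl]-1-[4-methoxy-3-(triisopropylsilyloxy)phenyl]ethane-1,2-diol (both carbinol epimers) | COc1ccc(C(O)(CO)[C@@H]2CO[C@H](c3ccc(OC)c(O[Si](C(C)C)(C(C)C)C(C)C)c3)[C@H]2CO)cc1O[Si](C(C)C)(C(C)C)C(C)C | intermediate
11 | [(3S,4R,5S)-4-(hydroxymethyl)-5-[4-methoxy-3-(triisopropylsilyloxy)phenyl]oxolan-3-yl][4-methoxy-3-(triisopropylsilyloxy)phenyl]methanone | COc1ccc(C(=O)[C@@H]2CO[C@H](c3ccc(OC)c(O[Si](C(C)C)(C(C)C)C(C)C)c3)[C@H]2CO)cc1O[Si](C(C)C)(C(C)C)C(C)C | intermediate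
12 | (3-hydroxy-4-methoxyphenyl)[(3S,4R,5S)-5-(3-hydroxy-4-methoxyphenyl)-4-(hydroxymethyl)oxolan-3-yl]methanone | COc1ccc(C(=O)[C@@H]2CO[C@H](c3ccc(OC)c(O)c3)[C@H]2CO)cc1O | target

Total step count: 7. Longest linear sequence: 5 steps (1, 2, 5, 6, 7 or 3, 4, 5, 6, 7).

Steps most likely to fail

Step 5 (the proposed new method). The zwitterion may be captured too slowly, so that it recloses, adds 1,2 or isomerises the oxirane. Facial control may also erode, because the oxa-Michael addition is reversible and the ring closure then decides the configuration. The fallback uses only known chemistry and builds the ring stepwise; it sets out from 2 and comes back at 12. Aldehyde 2 is converted with propane-1,3-dithiol and BF3·OEt2 into 2-Ar-1,3-dithiane F1. Lithiation (n-BuLi, THF, −78 °C), conjugate addition to commercial (5R)-5-(l-menthyloxy)furan-2(5H)-one anti to the menthyloxy group and trapping of the lactone enolate with a second portion of 2 (aldol anti to the new C4 substituent) should give the trans,trans lactone adduct F2. LiAlH4 reduces lactone and acetal to the dithianyl triol F3 with loss of menthol. Mild acid (camphorsulfonic acid, CH2Cl2) ionises the benzylic carbinol, and the C5 hydroxyl closes the 2,3-trans oxolane dithiane F4. MeI and CaCO3 in aqueous MeCN unmask the C4-epimeric ketone F5 (3,4-cis). The conditions of step 7 then remove the silyl groups and equilibrate C4, giving 12.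

Step 7. Equilibration at C4 may stall with material resting as the cis-fused hemiketal, or the basic medium may open the ring by β-elimination or oxidise the phenoxides. The fallback removes the hemiketal sink and separates the two events; it sets out from 9 and comes back at 12. The primary alcohol of 9 is silylated (TIPSOTf, 2,6-lutidine) to the tris-silyl alkene F6. Lemieux–Johnson cleavage and equilibration with DBU in toluene, where the bulky silyloxymethyl group enforces the trans arrangement, give the tris-silyl trans ketone F7. Non-basic desilylation (TBAF buffered with AcOH, or HF·pyridine) then gives 12.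

Step 4. Zerovalent palladium may re-ionise the product vinyl oxirane under the coupling conditions, which leads to isomerisation (2,5-dihydrofuran, enal) or oligomers. The fallback avoids palladium; it sets out from 2 and comes back at 7. Vinylmagnesium bromide adds to 2 to give the allylic alcohol F8, and MnO2 oxidises it to the aryl vinyl ketone F9, which is used at once. Nucleophilic epoxidation (tBuOOH, DBU, CH2Cl2, 0 °C) gives the aroyl oxirane F10, and Wittig methylenation (Ph3P=CH2, THF) gives 7.

Further compounds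
F1 | step 5 | 2-[4-methoxy-3-(triisopropylsilyloxy)phenyl]-1,3-dithiane | COc1ccc(C2SCCCS2)cc1O[Si](C(C)C)(C(C)C)C(C)C
F2 | step 5 | (3S,4R,5R)-3-{hydroxy[4-methoxy-3-(triisopropylsilyloxy)phenyl]methyl}-4-{2-[4-methoxy-3-(triisopropylsilyloxy)phenyl]-1,3-dithian-2-yl}-5-[(1R,2S,5R)-menthyloxy]oxolan-2-one (carbinol epimers) | COc1ccc(C2(SCCCS2)[C@H]3[C@H](O[C@@H]4C[C@H](C)CC[C@H]4C(C)C)OC(=O)[C@@H]3C(O)c5ccc(OC)c(O[Si](C(C)C)(C(C)C)C(C)C)c5)cc1O[Si](C(C)C)(C(C)C)C(C)C
F3 | step 5 | (2R,3R)-2-{hydroxy[4-methoxy-3-(triisopropylsilyloxy)phenyl]methyl}-3-{2-[4-methoxy-3-(triisopropylsilyloxy)phenyl]-1,3-dithian-2-yl}butane-1,4-diol (carbinol epimers) | OC[C@H](C1(SCCCS1)c2ccc(OC)c(O[Si](C(C)C)(C(C)C)C(C)C)c2)[C@H](CO)C(O)c3ccc(OC)c(O[Si](C(C)C)(C(C)C)C(C)C)c3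
F4 | step 5 | [(2S,3R,4R)-2-[4-methoxy-3-(triisopropylsilyloxy)phenyl]-4-{2-[4-methoxy-3-(triisopropylsilyloxy)phenyl]-1,3-dithian-2-yl}oxolan-3-yl]methanol | COc1ccc(C2(SCCCS2)[C@H]3CO[C@H](c4ccc(OC)c(O[Si](C(C)C)(C(C)C)C(C)C)c4)[C@H]3CO)cc1O[Si](C(C)C)(C(C)C)C(C)C
F5 | step 5 | [(3R,4R,5S)-4-(hydroxymethyl)-5-[4-methoxy-3-(triisopropylsilyloxy)phenyl]oxolan-3-yl][4-methoxy-3-(triisopropylsilyloxy)phenyl]methanone (C4 epimer of 11) | COc1ccc(C(=O)[C@H]2CO[C@H](c3ccc(OC)c(O[Si](C(C)C)(C(C)C)C(C)C)c3)[C@H]2CO)cc1O[Si](C(C)C)(C(C)C)C(C)C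
F6 | step 7 | triisopropyl{[(2S,3R,4R)-2-[4-methoxy-3-(triisopropylsilyloxy)phenyl]-4-{1-[4-methoxy-3-(triisopropylsilyloxy)phenyl]ethenyl}oxolan-3-yl]methoxy}silane | COc1ccc(C(=C)[C@@H]2CO[C@H](c3ccc(OC)c(O[Si](C(C)C)(C(C)C)C(C)C)c3)[C@H]2CO[Si](C(C)C)(C(C)C)C(C)C)cc1O[Si](C(C)C)(C(C)C)C(C)C
F7 | step 7 | [(3S,4R,5S)-5-[4-methoxy-3-(triisopropylsilyloxy)phenyl]-4-[(triisopropylsilyloxy)methyl]oxolan-3-yl][4-methoxy-3-(triisopropylsilyloxy)phenyl]methanone | COc1ccc(C(=O)[C@@H]2CO[C@H](c3ccc(OC)c(O[Si](C(C)C)(C(C)C)C(C)C)c3)[C@H]2CO[Si](C(C)C)(C(C)C)C(C)C)cc1O[Si](C(C)C)(C(C)C)C(C)C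
F8 | step 4 | rac-1-[4-methoxy-3-(triisopropylsilyloxy)phenyl]prop-2-en-1-ol | COc1ccc(C(O)C=C)cc1O[Si](C(C)C)(C(C)C)C(C)C
F9 | step 4 | 1-[4-methoxy-3-(triisopropylsilyloxy)phenyl]prop-2-en-1-one | COc1ccc(C(=O)C=C)cc1O[Si](C(C)C)(C(C)C)C(C)C
F10 | step 4 | rac-[4-methoxy-3-(triisopropylsilyloxy)phenyl](oxiran-2-yl)methanone | COc1ccc(C(=O)C2CO2)cc1O[Si](C(C)C)(C(C)C)C(C)C
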